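**Retrosynthetic overview**

1. Endgame: the hydroquinone comes from its quinone (dithionite), the quinone from the 18,21‑di‑O‑methyl arene (ceric oxidation), the C7 carbamate from the C7 alcohol; O15 travels as a TBS ether.
2. Key disconnection C7–C8: in the 19‑membered lactam ring the C7 carbinol is allylic to the (E)‑C8(CH3)=C9H alkene. This hydroxy/trisubstituted‑alkene pair is the retron of a nickel‑catalysed reductive alkyne–aldehyde cyclization of a seco‑ynal (C8≡C9 methyl alkyne plus C7 aldehyde), which makes the ring, the alkene geometry and C7 in one operation. The C6 methyl stereocentre next to C7, and CH3 on C8 against the branched C10 on C9, supply the facial and regiochemical bias.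
3. The seco‑ynal comes from the amide bond N–C1 between aniline fragment A (C8–C21) and (2E,4Z)‑dienoic acid fragment B (C1–C7; C6 from the (R)‑Roche ester, alkenes by Still–Gennari and Wittig olefinations).
4. Fragment A comes from 2,5‑dimethoxy‑3‑nitrobenzaldehyde: (Z)‑crotylboration (C14, C15), catalytic asymmetric propenylzinc addition (C12), Sharpless epoxidation and alkynylalane opening (C11, C10 and the methyl alkyne), double O‑methylation.
5. Ring order: the arene is bought; an epoxide exists only in steps 7–8; the 19‑membered lactam is the only ring built and is closed in step 21.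

Key step: step 21

Remark on the chemistry: ansamycin numbering is used (C1 amide carbonyl … C15 benzylic carbinol, C16–C21 arene); the target is read as 6S,7R,10S,11R,12S,14S,15R with 2E,4Z,8E alkenes. (c‑C6H11)2BH is taken as a freshly prepared stock reagent.

**Fragment A (C8–C21)**

Step 1
Reactants: 1 2-hydroxy-5-methoxy-3-nitrobenzaldehyde
Product: 2 2,5-dimethoxy-3-nitrobenzaldehyde
Conditions: MeI, K2CO3, DMF, 40 °C
Reagents that add atoms: iodomethane, CI
Why: Williamson O‑methylation (SN2) of the acidic ortho‑nitrophenol should proceed cleanly and gives the non‑enolisable aldehyde needed for crotylation.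

Step 2
Reactants: 2 2,5-dimethoxy-3-nitrobenzaldehyde
Product: 4 (1R,2S)-1-(2,5-dimethoxy-3-nitrophenyl)-2-methylbut-3-en-1-ol, via diisopinocampheylborinate ester 3 (not isolated)
Conditions: cis-but-2-ene, n-BuLi, KOtBu, THF, −78 → −45 °C; (+)-B-methoxydiisopinocampheylborane (from (−)-α-pinene), −78 °C; BF3·OEt2; then 2, −78 °C; NaOH, H2O2, 0 °C → rt
Reagents that add atoms: (Z)-but-2-en-1-yldiisopinocampheylborane, made in the flask from cis-but-2-ene (C/C=C\C), C/C=C\CB([C@H]1C[C@H]2C[C@@H]([C@@H]1C)C2(C)C)[C@H]1C[C@H]2C[C@@H]([C@@H]1C)C2(C)C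
Why: Brown asymmetric crotylboration runs through a closed chair transition state, so the Z‑crotyl geometry should give the 14,15‑syn pair and the isopinocampheyl groups from (−)‑α‑pinene should direct addition to the aldehyde face that gives 15R (hence 14S), the alkaline peroxide work‑up freeing the alcohol from 3.

Step 3
Reactants: 4 (1R,2S)-1-(2,5-dimethoxy-3-nitrophenyl)-2-methylbut-3-en-1-ol
Product: 5 tert-butyl{[(1R,2S)-1-(2,5-dimethoxy-3-nitrophenyl)-2-methylbut-3-en-1-yl]oxy}dimethylsilane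
Conditions: TBSOTf, 2,6-lutidine, CH2Cl2, −78 → 0 °C
Reagents that add atoms: tert-butyldimethylsilyl trifluoromethanesulfonate, CC(C)(C)[Si](C)(C)OS(=O)(=O)C(F)(F)F
Why: silylation of a hindered secondary benzylic alcohol with the silyl triflate is routine and blocks O15 until step 24.

Step 4
Reactants: 5 tert-butyl{[(1R,2S)-1-(2,5-dimethoxy-3-nitrophenyl)-2-methylbut-3-en-1-yl]oxy}dimethylsilane
Product: 7 (3S,4R)-4-[(tert-butyldimethylsilyl)oxy]-4-(2,5-dimethoxy-3-nitrophenyl)-3-methylbutan-1-ol, via B-alkyl-9-borabicyclononane 6 (not isolated)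
Conditions: 9-BBN, THF, 0 °C → rt; then NaOH, H2O2, 0 °C
Reagents that add atoms: hydrogen peroxide, OO; 9-borabicyclo[3.3.1]nonane, B1C2CCCC1CCC2 (boron of 6 only)
Why: hydroboration–oxidation with the bulky borane should place boron on the terminal carbon (anti‑Markovnikov) and leave the nitroarene and silyl ether untouched, giving the primary C12 alcohol with C13 as CH2.

Step 5
Reactants: 7 (3S,4R)-4-[(tert-butyldimethylsilyl)oxy]-4-(2,5-dimethoxy-3-nitrophenyl)-3-methylbutan-1-ol
Product: 8 (3S,4R)-4-[(tert-butyldimethylsilyl)oxy]-4-(2,5-dimethoxy-3-nitrophenyl)-3-methylbutanal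
Conditions: Dess–Martin periodinane, CH2Cl2, rt
Reagents that add atoms: none
Why: Dess–Martin oxidation gives the aldehyde under neutral conditions, and the nearest stereocentre is β to the carbonyl and cannot epimerise.

Step 6
Reactants: 8 (3S,4R)-4-[(tert-butyldimethylsilyl)oxy]-4-(2,5-dimethoxy-3-nitrophenyl)-3-methylbutanal
Product: 9 (2E,4S,6S,7R)-7-[(tert-butyldimethylsilyl)oxy]-7-(2,5-dimethoxy-3-nitrophenyl)-6-methylhept-2-en-4-ol
Conditions: propyne, (c-C6H11)2BH, toluene, 0 °C → rt; Me2Zn, −78 °C; (2R)-(+)-3-exo-morpholinoisoborneol (5 mol %); then 8, −30 → 0 °C; H2O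
Reagents that add atoms: propyne, CC#C
Why: syn hydroboration of propyne gives the (E)‑propenylborane, and after boron‑to‑zinc exchange the amino‑alcohol‑catalysed alkenylzinc addition should deliver the propenyl group to the Re face of the aldehyde under catalyst control (12S), organozinc reagents being compatible with the nitro group.

Step 7
Reactants: 9 (2E,4S,6S,7R)-7-[(tert-butyldimethylsilyl)oxy]-7-(2,5-dimethoxy-3-nitrophenyl)-6-methylhept-2-en-4-ol
Product: 10 (1S,3S,4R)-4-[(tert-butyldimethylsilyl)oxy]-4-(2,5-dimethoxy-3-nitrophenyl)-3-methyl-1-[(2S,3S)-3-methyloxiran-2-yl]butan-1-ol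
Conditions: Ti(OiPr)4 (10 mol %), L-(+)-diisopropyl tartrate (12 mol %), t-BuOOH, 4 Å molecular sieves, CH2Cl2, −20 °C
Reagents that add atoms: tert-butyl hydroperoxide, CC(C)(C)OO
Why: Sharpless asymmetric epoxidation with the L‑(+)‑tartrate is stereochemically matched with the (S)‑allylic alcohol (its fast‑reacting enantiomer), so the (10S,11S)‑epoxide anti to the C12 hydroxyl should form while any minor C12 epimer reacts slowly and is left behind.

Step 8
Reactants: 10 (1S,3S,4R)-4-[(tert-butyldimethylsilyl)oxy]-4-(2,5-dimethoxy-3-nitrophenyl)-3-methyl-1-[(2S,3S)-3-methyloxiran-2-yl]butan-1-ol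
Product: 11 (1R,2S,4S,5R,6S)-1-[(tert-butyldimethylsilyl)oxy]-1-(2,5-dimethoxy-3-nitrophenyl)-2,6-dimethylnon-7-yne-4,5-diol
Conditions: 1-propynyllithium, Et2AlCl, toluene, 0 °C; then 10, 0 °C → rt; aq. KNaC4H4O6
Reagents that add atoms: diethyl(prop-1-yn-1-yl)aluminium, CC#C[Al](CC)CC (from 1-propynyllithium, [Li]C#CC, and Et2AlCl)
Why: the alkynylalane, anchored on the C12 alkoxide, should open the 2,3‑epoxy alcohol at its distal, methyl‑bearing carbon C10 by SN2 with inversion, which installs the C8≡C9 methyl alkyne and turns the trans‑epoxide into the 10,11‑syn/11,12‑anti triad (10S,11R,12S).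

Step 9
Reactants: 11 (1R,2S,4S,5R,6S)-1-[(tert-butyldimethylsilyl)oxy]-1-(2,5-dimethoxy-3-nitrophenyl)-2,6-dimethylnon-7-yne-4,5-diol
Product: 12 tert-butyl{[(1R,2S,4S,5R,6S)-1-(2,5-dimethoxy-3-nitrophenyl)-4,5-dimethoxy-2,6-dimethylnon-7-yn-1-yl]oxy}dimethylsilane
Conditions: NaH, MeI, THF/DMF, 0 °C → rt
Reagents that add atoms: iodomethane, CI
Why: double Williamson methylation of the 1,2‑diol installs both aliphatic methyl ethers of the target at once, no other acidic or electrophilic site being present.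

Step 10
Reactants: 12 tert-butyl{[(1R,2S,4S,5R,6S)-1-(2,5-dimethoxy-3-nitrophenyl)-4,5-dimethoxy-2,6-dimethylnon-7-yn-1-yl]oxy}dimethylsilane
Product: 13 3-{(1R,2S,4S,5R,6S)-1-[(tert-butyldimethylsilyl)oxy]-4,5-dimethoxy-2,6-dimethylnon-7-yn-1-yl}-2,5-dimethoxyaniline (fragment A)
Conditions: Zn, AcOH/THF, 0 °C → rt
Reagents that add atoms: none
Why: dissolving‑metal reduction of the aromatic nitro group is chemoselective over the internal alkyne and the silyl ether because no hydrogenation catalyst is used.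

**Fragment B (C1–C7)**

Step 11
Reactants: 14 methyl (R)-3-hydroxy-2-methylpropanoate
Product: 15 methyl (R)-3-[(tert-butyldimethylsilyl)oxy]-2-methylpropanoate
Conditions: TBSCl, imidazole, CH2Cl2, rt
Reagents that add atoms: tert-butyldimethylsilyl chloride, CC(C)(C)[Si](C)(C)Cl
Why: standard silylation of a primary alcohol protects the future C7 oxygen.

Step 12
Reactants: 15 methyl (R)-3-[(tert-butyldimethylsilyl)oxy]-2-methylpropanoate
Product: 16 (R)-3-[(tert-butyldimethylsilyl)oxy]-2-methylpropanal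
Conditions: i-Bu2AlH, CH2Cl2, −78 °C; MeOH, then aq. KNaC4H4O6
Reagents that add atoms: none
Why: partial ester reduction stops at the tetrahedral aluminium hemiacetal at −78 °C, and the aldehyde released on work‑up is used cold and unpurified so that the α‑stereocentre (future C6) is kept.

Step 13
Reactants: 16 (R)-3-[(tert-butyldimethylsilyl)oxy]-2-methylpropanal
Product: 17 methyl (2Z,4S)-5-[(tert-butyldimethylsilyl)oxy]-4-methylpent-2-enoate
Conditions: (CF3CH2O)2P(O)CH2CO2Me, KN(SiMe3)2, 18-crown-6, THF, −78 °C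
Reagents that add atoms: methyl bis(2,2,2-trifluoroethyl)phosphonoacetate, COC(=O)CP(=O)(OCC(F)(F)F)OCC(F)(F)F
Why: the Still–Gennari olefination, with its fast and irreversible elimination from the kinetic adduct, should set the 4Z alkene.

Step 14
Reactants: 17 methyl (2Z,4S)-5-[(tert-butyldimethylsilyl)oxy]-4-methylpent-2-enoate
Product: 18 (2Z,4S)-5-[(tert-butyldimethylsilyl)oxy]-4-methylpent-2-en-1-ol
Conditions: i-Bu2AlH, CH2Cl2, −78 °C; aq. KNaC4H4O6
Reagents that add atoms: none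
Why: 1,2‑reduction of the enoate to the allylic alcohol keeps the Z geometry.

Step 15
Reactants: 18 (2Z,4S)-5-[(tert-butyldimethylsilyl)oxy]-4-methylpent-2-en-1-ol
Product: 19 (2Z,4S)-5-[(tert-butyldimethylsilyl)oxy]-4-methylpent-2-enal
Conditions: MnO2, CH2Cl2, rt
Reagents that add atoms: none
Why: MnO2 oxidises allylic alcohols selectively and, being neutral and heterogeneous, should not isomerise the (Z)‑enal.

Step 16
Reactants: 19 (2Z,4S)-5-[(tert-butyldimethylsilyl)oxy]-4-methylpent-2-enal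
Product: 20 ethyl (2E,4Z,6S)-7-[(tert-butyldimethylsilyl)oxy]-2,6-dimethylhepta-2,4-dienoate
Conditions: Ph3P=C(CH3)CO2Et, CH2Cl2, rt
Reagents that add atoms: ethyl 2-(triphenylphosphoranylidene)propanoate, CCOC(=O)C(C)=P(c1ccccc1)(c1ccccc1)c1ccccc1
Why: the Wittig reaction of the stabilised α‑methyl ylide is E‑selective and, run without added base, should leave the Z alkene and C6 untouched, giving the (2E,4Z)‑diene.

Step 17
Reactants: 20 ethyl (2E,4Z,6S)-7-[(tert-butyldimethylsilyl)oxy]-2,6-dimethylhepta-2,4-dienoate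
Product: 21 (2E,4Z,6S)-7-[(tert-butyldimethylsilyl)oxy]-2,6-dimethylhepta-2,4-dienoic acid (fragment B)
Conditions: LiOH, THF/MeOH/H2O, rt; then aq. HCl to pH 4, 0 °C
Reagents that add atoms: lithium hydroxide, [Li+].[OH-]
Why: saponification of the dienoate spares the primary TBS ether and the diene geometry, and brief cold acidification releases the acid.

**Union, ring closure and endgame**

Step 18
Reactants: 21 (2E,4Z,6S)-7-[(tert-butyldimethylsilyl)oxy]-2,6-dimethylhepta-2,4-dienoic acid; 13 3-{(1R,2S,4S,5R,6S)-1-[(tert-butyldimethylsilyl)oxy]-4,5-dimethoxy-2,6-dimethylnon-7-yn-1-yl}-2,5-dimethoxyaniline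
Product: 23 (2E,4Z,6S)-7-[(tert-butyldimethylsilyl)oxy]-N-(3-{(1R,2S,4S,5R,6S)-1-[(tert-butyldimethylsilyl)oxy]-4,5-dimethoxy-2,6-dimethylnon-7-yn-1-yl}-2,5-dimethoxyphenyl)-2,6-dimethylhepta-2,4-dienamide, via acid chloride 22 (not isolated)
Conditions: 1-chloro-N,N,2-trimethylprop-1-en-1-amine, CH2Cl2, 0 °C; then 13, pyridine, 0 °C → rt
Reagents that add atoms: 1-chloro-N,N,2-trimethylprop-1-en-1-amine, CC(C)=C(Cl)N(C)C (chlorine of 22 only)
Why: the α‑chloroenamine makes the acid chloride without free HCl, so the silyl ether and the (E,Z)‑diene survive, and the hindered aniline is then N‑acylated (amide formation via acid chloride).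

Step 19
Reactants: 23 (2E,4Z,6S)-7-[(tert-butyldimethylsilyl)oxy]-N-(3-{(1R,2S,4S,5R,6S)-1-[(tert-butyldimethylsilyl)oxy]-4,5-dimethoxy-2,6-dimethylnon-7-yn-1-yl}-2,5-dimethoxyphenyl)-2,6-dimethylhepta-2,4-dienamide
Product: 24 (2E,4Z,6S)-N-(3-{(1R,2S,4S,5R,6S)-1-[(tert-butyldimethylsilyl)oxy]-4,5-dimethoxy-2,6-dimethylnon-7-yn-1-yl}-2,5-dimethoxyphenyl)-7-hydroxy-2,6-dimethylhepta-2,4-dienamide
Conditions: HF·pyridine, pyridine, THF, 0 °C
Reagents that add atoms: none
Why: buffered fluoride desilylation should remove the unhindered primary TBS ether much faster than the hindered secondary benzylic one at O15.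

Step 20
Reactants: 24 (2E,4Z,6S)-N-(3-{(1R,2S,4S,5R,6S)-1-[(tert-butyldimethylsilyl)oxy]-4,5-dimethoxy-2,6-dimethylnon-7-yn-1-yl}-2,5-dimethoxyphenyl)-7-hydroxy-2,6-dimethylhepta-2,4-dienamide
Product: 25 (2E,4Z,6S)-N-(3-{(1R,2S,4S,5R,6S)-1-[(tert-butyldimethylsilyl)oxy]-4,5-dimethoxy-2,6-dimethylnon-7-yn-1-yl}-2,5-dimethoxyphenyl)-2,6-dimethyl-7-oxohepta-2,4-dienamide (seco-ynal)
Conditions: Dess–Martin periodinane, NaHCO3, CH2Cl2, 0 °C; filtered cold and used at once
Reagents that add atoms: none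
Why: buffered Dess–Martin oxidation gives the aldehyde without acid or base that would epimerise C6 or move the C4=C5 alkene into conjugation.

Step 21
Reactants: 25 (2E,4Z,6S)-N-(3-{(1R,2S,4S,5R,6S)-1-[(tert-butyldimethylsilyl)oxy]-4,5-dimethoxy-2,6-dimethylnon-7-yn-1-yl}-2,5-dimethoxyphenyl)-2,6-dimethyl-7-oxohepta-2,4-dienamide
Product: 27 macrocyclic C7 alcohol (2E,4Z,6S,7R,8E,10S,11R,12S,14S,15R; the target skeleton with free 7-OH in place of the carbamate, TBS on O15 and methyl ethers on O18 and O21), via C7 triethylsilyl ether 26 (not isolated)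
Conditions: Ni(cod)2 (30 mol %), 1,3-bis(2,4,6-trimethylphenyl)imidazol-2-ylidene (30 mol %), Et3SiH (5 equiv), THF, 2 mM, slow addition of 25, rt; then HF·pyridine, pyridine, 0 °C
Reagents that add atoms: triethylsilane, CC[SiH](CC)CC (silyl group of 26; only hydrogen stays in 27)
Why: The zerovalent nickel–carbene complex binds the C8≡C9 alkyne and the C7 aldehyde and undergoes oxidative cyclization to a five‑membered oxanickelacycle (C7–C8 bond), after which σ‑bond metathesis with Et3SiH silylates the oxygen and the nickel hydride reductively eliminates onto C9, so that C7 and H are added syn across the alkyne. The closest known reaction type is the nickel‑catalysed reductive macrocyclization of ynals with carbene ligands and silanes, which gives endocyclic (E)‑allylic silyl ethers in large rings. The 19‑membered lactam ring is closed in the endocyclic mode (19‑endo‑dig, both alkyne carbons become ring atoms), and the syn addition fixes the (8E) trisubstituted alkene. The new C7 stereocentre should be controlled by the adjacent C6 methyl stereocentre (Felkin–Anh: C8 approaches anti to the C5 alkenyl group, past hydrogen), which predicts the 6,7‑syn 7R alcohol. The step needs regioselectivity for C8 over C9, secured with a small carbene ligand by the small CH3 on C8 against the α‑branched C10 on C9, and chemoselectivity for the alkyne over the dienamide, secured because the diene terminus C2 is fully substituted and electron‑poor and C5 is only one carbon from C7, while high dilution suppresses dimers. The buffered fluoride work‑up should cleave only the triethylsilyl ether of 26 and leave the hindered O15 silyl ether.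

Step 22
Reactants: 27 macrocyclic C7 alcohol
Product: 29 macrocyclic C7 carbamate (15-O-TBS and 18,21-di-O-methyl derivative of the target), via N-trichloroacetyl carbamate 28 (not isolated)
Conditions: Cl3CC(O)NCO, CH2Cl2, 0 °C; then K2CO3 (cat.), MeOH, rt
Reagents that add atoms: trichloroacetyl isocyanate, O=C=NC(=O)C(Cl)(Cl)Cl
Why: the secondary alcohol adds to the highly electrophilic acyl isocyanate far faster than the anilide NH, and mild methanolysis removes the trichloroacetyl group to leave the primary carbamate (standard carbamoylation).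

Step 23
Reactants: 29 macrocyclic C7 carbamate
Product: 30 15-O-TBS benzoquinone (quinone form of the target, O15 silylated)
Conditions: (NH4)2Ce(NO3)6, MeCN/H2O, 0 °C
Reagents that add atoms: water, O
Why: ceric oxidative demethylation of the 1,4‑dimethoxyarene proceeds through the arene radical cation, water addition and loss of methanol to the p‑quinone, and the silyl ether keeps the benzylic carbinol from fragmenting.

Step 24
Reactants: 30 15-O-TBS benzoquinone
Product: 31 15-hydroxy benzoquinone (quinone form of the target)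
Conditions: 48 % aq. HF, MeCN, 0 °C → rt
Reagents that add atoms: none
Why: acidic fluoride desilylation is safe at this stage because the quinone is electron‑poor, so the C15–O bond should not ionise, and the carbamate and dienamide tolerate HF.

Step 25
Reactants: 31 15-hydroxy benzoquinone
Product: 32 target hydroquinone, CNP0532580.1
Conditions: Na2S2O4, EtOAc/H2O, rt, under argon
Reagents that add atoms: none
Why: dithionite reduces the quinone to the hydroquinone under neutral biphasic conditions, nothing else in the molecule being reducible.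

**Compound list**

1 | 2-hydroxy-5-methoxy-3-nitrobenzaldehyde | O=Cc1cc(OC)cc([N+](=O)[O-])c1O | starting material
2 | 2,5-dimethoxy-3-nitrobenzaldehyde | O=Cc1cc(OC)cc([N+](=O)[O-])c1OC | intermediate
3 | diisopinocampheylborinate ester of 4 (not isolated) | C=C[C@H](C)[C@@H](OB([C@H]1C[C@H]2C[C@@H]([C@@H]1C)C2(C)C)[C@H]1C[C@H]2C[C@@H]([C@@H]1C)C2(C)C)c1cc(OC)cc([N+](=O)[O-])c1OC | intermediate
4 | (1R,2S)-1-(2,5-dimethoxy-3-nitrophenyl)-2-methylbut-3-en-1-ol | C=C[C@H](C)[C@@H](O)c1cc(OC)cc([N+](=O)[O-])c1OC | intermediate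
5 | TBS ether of 4 | C=C[C@H](C)[C@@H](O[Si](C)(C)C(C)(C)C)c1cc(OC)cc([N+](=O)[O-])c1OC | intermediate
6 | B-alkyl-9-borabicyclononane from 5 (not isolated) | B1(CC[C@H](C)[C@@H](O[Si](C)(C)C(C)(C)C)c3cc(OC)cc([N+](=O)[O-])c3OC)C2CCCC1CCC2 | intermediate
7 | (3S,4R)-4-[(tert-butyldimethylsilyl)oxy]-4-(2,5-dimethoxy-3-nitrophenyl)-3-methylbutan-1-ol | OCC[C@H](C)[C@@H](O[Si](C)(C)C(C)(C)C)c1cc(OC)cc([N+](=O)[O-])c1OC | intermediate
8 | (3S,4R)-4-[(tert-butyldimethylsilyl)oxy]-4-(2,5-dimethoxy-3-nitrophenyl)-3-methylbutanal | O=CC[C@H](C)[C@@H](O[Si](C)(C)C(C)(C)C)c1cc(OC)cc([N+](=O)[O-])c1OC | intermediate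
9 | (2E,4S,6S,7R)-7-[(tert-butyldimethylsilyl)oxy]-7-(2,5-dimethoxy-3-nitrophenyl)-6-methylhept-2-en-4-ol | C/C=C/[C@@H](O)C[C@H](C)[C@@H](O[Si](C)(C)C(C)(C)C)c1cc(OC)cc([N+](=O)[O-])c1OC | intermediate
10 | (1S,3S,4R)-4-[(tert-butyldimethylsilyl)oxy]-4-(2,5-dimethoxy-3-nitrophenyl)-3-methyl-1-[(2S,3S)-3-methyloxiran-2-yl]butan-1-ol | C[C@@H]1O[C@H]1[C@@H](O)C[C@H](C)[C@@H](O[Si](C)(C)C(C)(C)C)c1cc(OC)cc([N+](=O)[O-])c1OC | intermediate
11 | (1R,2S,4S,5R,6S)-1-[(tert-butyldimethylsilyl)oxy]-1-(2,5-dimethoxy-3-nitrophenyl)-2,6-dimethylnon-7-yne-4,5-diol | CC#C[C@H](C)[C@@H](O)[C@@H](O)C[C@H](C)[C@@H](O[Si](C)(C)C(C)(C)C)c1cc(OC)cc([N+](=O)[O-])c1OC | intermediate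
12 | tert-butyl{[(1R,2S,4S,5R,6S)-1-(2,5-dimethoxy-3-nitrophenyl)-4,5-dimethoxy-2,6-dimethylnon-7-yn-1-yl]oxy}dimethylsilane | CC#C[C@H](C)[C@@H](OC)[C@@H](OC)C[C@H](C)[C@@H](O[Si](C)(C)C(C)(C)C)c1cc(OC)cc([N+](=O)[O-])c1OC | intermediate
13 | 3-{(1R,2S,4S,5R,6S)-1-[(tert-butyldimethylsilyl)oxy]-4,5-dimethoxy-2,6-dimethylnon-7-yn-1-yl}-2,5-dimethoxyaniline (fragment A) | CC#C[C@H](C)[C@@H](OC)[C@@H](OC)C[C@H](C)[C@@H](O[Si](C)(C)C(C)(C)C)c1cc(OC)cc(N)c1OC | intermediate
14 | methyl (R)-3-hydroxy-2-methylpropanoate | OC[C@@H](C)C(=O)OC | starting material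
15 | methyl (R)-3-[(tert-butyldimethylsilyl)oxy]-2-methylpropanoate | CC(C)(C)[Si](C)(C)OC[C@@H](C)C(=O)OC | intermediate
16 | (R)-3-[(tert-butyldimethylsilyl)oxy]-2-methylpropanal | CC(C)(C)[Si](C)(C)OC[C@@H](C)C=O | intermediate
17 | methyl (2Z,4S)-5-[(tert-butyldimethylsilyl)oxy]-4-methylpent-2-enoate | CC(C)(C)[Si](C)(C)OC[C@@H](C)/C=C\C(=O)OC | intermediate
18 | (2Z,4S)-5-[(tert-butyldimethylsilyl)oxy]-4-methylpent-2-en-1-ol | CC(C)(C)[Si](C)(C)OC[C@@H](C)/C=C\CO | intermediate
19 | (2Z,4S)-5-[(tert-butyldimethylsilyl)oxy]-4-methylpent-2-enal | CC(C)(C)[Si](C)(C)OC[C@@H](C)/C=C\C=O | intermediate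
20 | ethyl (2E,4Z,6S)-7-[(tert-butyldimethylsilyl)oxy]-2,6-dimethylhepta-2,4-dienoate | CC(C)(C)[Si](C)(C)OC[C@@H](C)/C=C\C=C(/C)C(=O)OCC | intermediate
21 | (2E,4Z,6S)-7-[(tert-butyldimethylsilyl)oxy]-2,6-dimethylhepta-2,4-dienoic acid (fragment B) | CC(C)(C)[Si](C)(C)OC[C@@H](C)/C=C\C=C(/C)C(=O)O | intermediate
22 | acid chloride of 21 (not isolated) | CC(C)(C)[Si](C)(C)OC[C@@H](C)/C=C\C=C(/C)C(=O)Cl | intermediate
23 | seco-amide, 7-OTBS (name as in step 18) | CC#C[C@H](C)[C@@H](OC)[C@@H](OC)C[C@H](C)[C@@H](O[Si](C)(C)C(C)(C)C)c1cc(OC)cc(NC(=O)/C(C)=C/C=C\[C@H](C)CO[Si](C)(C)C(C)(C)C)c1OC | intermediate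
24 | seco-alcohol, 7-OH (name as in step 19) | CC#C[C@H](C)[C@@H](OC)[C@@H](OC)C[C@H](C)[C@@H](O[Si](C)(C)C(C)(C)C)c1cc(OC)cc(NC(=O)/C(C)=C/C=C\[C@H](C)CO)c1OC | intermediate
25 | seco-ynal, 7-oxo (name as in step 20) | CC#C[C@H](C)[C@@H](OC)[C@@H](OC)C[C@H](C)[C@@H](O[Si](C)(C)C(C)(C)C)c1cc(OC)cc(NC(=O)/C(C)=C/C=C\[C@H](C)C=O)c1OC | intermediate
26 | C7 triethylsilyl ether of 27 (not isolated) | CO[C@H]1[C@@H](OC)C[C@H](C)[C@@H](O[Si](C)(C)C(C)(C)C)c2cc(OC)cc(c2OC)NC(=O)/C(C)=C/C=C\[C@H](C)[C@@H](O[Si](CC)(CC)CC)/C(C)=C/[C@@H]1C | intermediate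
27 | macrocyclic C7 alcohol (2E,4Z,6S,7R,8E,10S,11R,12S,14S,15R; 15-OTBS; 18,21-di-OMe) | CO[C@H]1[C@@H](OC)C[C@H](C)[C@@H](O[Si](C)(C)C(C)(C)C)c2cc(OC)cc(c2OC)NC(=O)/C(C)=C/C=C\[C@H](C)[C@@H](O)/C(C)=C/[C@@H]1C | intermediate
28 | N-trichloroacetyl carbamate of 27 (not isolated) | CO[C@H]1[C@@H](OC)C[C@H](C)[C@@H](O[Si](C)(C)C(C)(C)C)c2cc(OC)cc(c2OC)NC(=O)/C(C)=C/C=C\[C@H](C)[C@@H](OC(=O)NC(=O)C(Cl)(Cl)Cl)/C(C)=C/[C@@H]1C | intermediate
29 | macrocyclic C7 carbamate (15-OTBS; 18,21-di-OMe) | CO[C@H]1[C@@H](OC)C[C@H](C)[C@@H](O[Si](C)(C)C(C)(C)C)c2cc(OC)cc(c2OC)NC(=O)/C(C)=C/C=C\[C@H](C)[C@@H](OC(N)=O)/C(C)=C/[C@@H]1C | intermediate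
30 | 15-O-TBS benzoquinone | CO[C@H]1[C@@H](OC)C[C@H](C)[C@@H](O[Si](C)(C)C(C)(C)C)C2=CC(=O)C=C(C2=O)NC(=O)/C(C)=C/C=C\[C@H](C)[C@@H](OC(N)=O)/C(C)=C/[C@@H]1C | intermediate
31 | 15-hydroxy benzoquinone | CO[C@H]1[C@@H](OC)C[C@H](C)[C@@H](O)C2=CC(=O)C=C(C2=O)NC(=O)/C(C)=C/C=C\[C@H](C)[C@@H](OC(N)=O)/C(C)=C/[C@@H]1C | intermediate
32 | CNP0532580.1 (hydroquinone) | CO[C@H]1[C@@H](OC)C[C@H](C)[C@@H](O)c2cc(O)cc(c2O)NC(=O)/C(C)=C/C=C\[C@H](C)[C@@H](OC(N)=O)/C(C)=C/[C@@H]1C | target

**Step count and risks**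

Total: 25 steps. Longest linear sequence: 18 steps (steps 1–10, then 18–25); fragment B contributes 7 steps (11–17).

Steps most likely to fail:

1. Step 21 (with its labile substrate from step 20). What may go wrong: epimerisation at C6 or migration of the C4=C5 alkene into conjugation while the ynal waits at high dilution; sequestration of the zerovalent nickel by the dienamide; bond formation at C9 (exocyclic mode); poor facial selectivity at C7. Fallback: the same ring bond is closed by a Nozaki–Hiyama–Kishi reaction of a preformed C8 iodide, which fixes regiochemistry and alkene geometry beforehand and tolerates the dienamide. It sets out from seco‑alcohol 24. Bu3SnH with PdCl2(PPh3)2 (cat.) in THF should add tin to the less hindered, methyl‑bearing alkyne carbon to give the (E)‑C8 vinylstannane F1. I2 in CH2Cl2 at 0 °C should give the (E)‑C8 vinyl iodide F2 with retention. Buffered Dess–Martin oxidation should give the iodo aldehyde F3. CrCl2 with NiCl2 (cat.) in DMSO/THF at high dilution should then close the ring and return to the route at 27.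

2. Step 8. What may go wrong: opening of the epoxide at C11 instead of C10, or consumption of the organoaluminium reagent by the nitro group. Fallback: C10 and C11 are set by an acyclic allenylstannane addition instead of an epoxide opening. It sets out from allylic alcohol 9. NaH/MeI should give the C12 methyl ether F4. OsO4 (cat.), NaIO4 and 2,6‑lutidine in dioxane/H2O should cleave the propenyl group to the α‑methoxy aldehyde F5. Tributyl(penta‑2,3‑dien‑2‑yl)stannane (its enantiomer chosen to give F6; from enantioenriched pent‑3‑yn‑2‑yl methanesulfonate) with BF3·OEt2 in CH2Cl2 at −78 °C should add by anti‑SE2′ under Felkin–Anh control to give the 10,11‑syn/11,12‑anti homopropargylic alcohol F6. NaH/MeI then returns to the route at 12.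

3. Step 6. What may go wrong: poor facial selectivity on an α‑unbranched aldehyde through competing uncatalysed addition, or methyl instead of propenyl transfer. Fallback: C12 is set by reduction instead of addition. It sets out from aldehyde 8. The same propenylzinc reagent without ligand should give the C12‑epimeric allylic alcohol mixture F7. Dess–Martin oxidation should give the (E)‑enone F8. Corey–Bakshi–Shibata reduction with (R)‑2‑methyl‑CBS‑oxazaborolidine and BH3·SMe2 at −40 °C (alkenyl as the large group) should give the 12S alcohol and return to the route at 9.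

**Further compounds**

F1 | step 21 | (2E,4Z,6S)-N-(3-{(1R,2S,4S,5R,6S,7E)-1-[(tert-butyldimethylsilyl)oxy]-4,5-dimethoxy-2,6-dimethyl-8-(tributylstannyl)non-7-en-1-yl}-2,5-dimethoxyphenyl)-7-hydroxy-2,6-dimethylhepta-2,4-dienamide | CCCC[Sn](CCCC)(CCCC)/C(C)=C/[C@H](C)[C@@H](OC)[C@@H](OC)C[C@H](C)[C@@H](O[Si](C)(C)C(C)(C)C)c1cc(OC)cc(NC(=O)/C(C)=C/C=C\[C@H](C)CO)c1OC
F2 | step 21 | (2E,4Z,6S)-N-(3-{(1R,2S,4S,5R,6S,7E)-1-[(tert-butyldimethylsilyl)oxy]-8-iodo-4,5-dimethoxy-2,6-dimethylnon-7-en-1-yl}-2,5-dimethoxyphenyl)-7-hydroxy-2,6-dimethylhepta-2,4-dienamide | I/C(C)=C/[C@H](C)[C@@H](OC)[C@@H](OC)C[C@H](C)[C@@H](O[Si](C)(C)C(C)(C)C)c1cc(OC)cc(NC(=O)/C(C)=C/C=C\[C@H](C)CO)c1OC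
F3 | step 21 | (2E,4Z,6S)-N-(3-{(1R,2S,4S,5R,6S,7E)-1-[(tert-butyldimethylsilyl)oxy]-8-iodo-4,5-dimethoxy-2,6-dimethylnon-7-en-1-yl}-2,5-dimethoxyphenyl)-2,6-dimethyl-7-oxohepta-2,4-dienamide | I/C(C)=C/[C@H](C)[C@@H](OC)[C@@H](OC)C[C@H](C)[C@@H](O[Si](C)(C)C(C)(C)C)c1cc(OC)cc(NC(=O)/C(C)=C/C=C\[C@H](C)C=O)c1OC
F4 | step 8 | tert-butyl{[(1R,2S,4S,5E)-1-(2,5-dimethoxy-3-nitrophenyl)-4-methoxy-2-methylhept-5-en-1-yl]oxy}dimethylsilane | C/C=C/[C@@H](OC)C[C@H](C)[C@@H](O[Si](C)(C)C(C)(C)C)c1cc(OC)cc([N+](=O)[O-])c1OC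
F5 | step 8 | (2S,4S,5R)-5-[(tert-butyldimethylsilyl)oxy]-5-(2,5-dimethoxy-3-nitrophenyl)-2-methoxy-4-methylpentanal | O=C[C@@H](OC)C[C@H](C)[C@@H](O[Si](C)(C)C(C)(C)C)c1cc(OC)cc([N+](=O)[O-])c1OC
F6 | step 8 | (1R,2S,4S,5R,6S)-1-[(tert-butyldimethylsilyl)oxy]-1-(2,5-dimethoxy-3-nitrophenyl)-4-methoxy-2,6-dimethylnon-7-yn-5-ol | CC#C[C@H](C)[C@@H](O)[C@@H](OC)C[C@H](C)[C@@H](O[Si](C)(C)C(C)(C)C)c1cc(OC)cc([N+](=O)[O-])c1OC
F7 | step 6 | (2E,6S,7R)-7-[(tert-butyldimethylsilyl)oxy]-7-(2,5-dimethoxy-3-nitrophenyl)-6-methylhept-2-en-4-ol, mixture of C4 epimers | C/C=C/C(O)C[C@H](C)[C@@H](O[Si](C)(C)C(C)(C)C)c1cc(OC)cc([N+](=O)[O-])c1OC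
F8 | step 6 | (2E,6S,7R)-7-[(tert-butyldimethylsilyl)oxy]-7-(2,5-dimethoxy-3-nitrophenyl)-6-methylhept-2-en-4-one | C/C=C/C(=O)C[C@H](C)[C@@H](O[Si](C)(C)C(C)(C)C)c1cc(OC)cc([N+](=O)[O-])c1OC
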